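| flask | solid substrate | first nucleophile | second nucleophile | remark | time |
|---|---|---|---|---|---|
| beta | 0.80 M | 0.56 M | 1.44 M | the very flask that is asked about, followed so far |  |
| theta | 0.54 M | 0.56 M | 1.44 M | run made earlier |  |
| flask | 0.80 M | 0.560 M | 1.44 M |  | 6.0 h |

| run | time / h | target / % | solid substrate / % |
|---|---|---|---|
| beta | 0.500 | 0 | 92.7 |
| beta | 1.00 | 1.3 | 85.4 |
| beta | 1.50 | 0.4 | 78.5 |
| beta | 2.00 | 1.1 | 72.8 |
| beta | 2.50 | 2.0 | 67.0 |
| beta | 3.00 | 3.8 | 61.5 |
| theta | 0.417 | 0.1 | 89.8 |
| theta | 1.33 | 1.9 | 72.4 |
| theta | 2.00 | 1.8 | 60.9 |
| theta | 3.00 | 4.4 | 44.3 |
| theta | 5.00 | 10.3 | 17.8 |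
| theta | 6.00 | 13.8 | 4.6 |

(standard deviation of a reading: 0.5 percentage points)

- the target standing at 6.0 h, as a percentage of the solid substrate charged
- the change that raises the amount of target at 6.0 h, in percent of the solid substrate charged most ("none" if none brings more than 2 percentage points) (birch / larch / maple / cedar / none)
- amount of target at 6.0 h, in percent of the solid substrate charged, after cedar

- birch: doubling the amount of first nucleophile, all else as stated
- larch: doubling the dissolution coefficient of the solid substrate, all else as stated
- maple: doubling the solubility of the solid substrate, all else as stated
- cedar: doubling the amount of second nucleophile, all else as stated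

- as a solid, counted per litre of solution: solid substrate
- at the start none of the solid substrate is in solution

We start from a leftover: at 6.00 h the theta run still holds 4.6% of its solid substrate. But percentages hide the link between the runs, so we turn them into molarity. By 3.00 h the beta flask has lost 0.308 M of solid substrate and the theta run 0.301 M, although their charges differ. So we read the theta run as the beta flask's future. Theta ends with 0.0745 M of target, which over the beta charge makes 9.32%.

For later times we replace the target curve by its mean. Let m be the late mean rate, the target gained per litre per hour over the second half of the theta run: 0.0169 M h⁻¹. The first half gives 0.00792 M h⁻¹, which is less than m, and this lag is an induction period. The error of the mean shows in the last hour of theta, which reads 0.0189 M h⁻¹, above m by 0.00200 M h⁻¹, though both carry the scatter.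

The forecast gives 9.2%, names cedar and puts that change at 17.5%, saying “doubling it should nearly double target”.

The flask gives 9.25% against our 9.32%; maple gains most, 7.5 percentage points, and cedar gives 8.11%.

    starting material → intermediate (k = 0.00250 min⁻¹)
    intermediate → side product (k = 0.00430 min⁻¹)
    solid substrate ⇌ starting material, rate k3*(cs3 - [starting material]) while solid is left; crystals form when [starting material] > cs3 (solubility = 0.620 M, k = 0.00350 min⁻¹)
    intermediate → solvolysis product (k = 0.0300 min⁻¹)
    2 starting material → self-condensation product (k = 4.20 × 10⁻⁶ M⁻¹ min⁻¹)
    first nucleophile + intermediate → target (k = 0.0610 M⁻¹ min⁻¹)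
    second nucleophile + intermediate → other capture product (k = 0.00850 M⁻¹ min⁻¹)

Now take the neighbour, the same flask read at 15 h, where the solid substrate stands at 0%. From 9.25% at 6.0 h we add m for the 9.00 h between, which gives 28.3%. The neighbour holds 27.6% of target.

The readings were generated by integration from invented constants, and the scatter is random.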